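Two things are asked of this flask: how it stands at the end of the run, and how much Q stands then.

    L + G → Q + G, rate k1*[L]*[G]/(1 + ([L]/Km1) + ([Q]/Kp1)) (Km1 = 1.1 mM, Kp1 = 0.77 mM, k1 = 4.1 × 10⁶ /M/s)
    G + X ⇌ G.X (K2 = 2.1 × 10⁶ /M, k2 = 1.9 × 10⁶ /M/s)
    2 L → L2 (k3 = 380 /M/s)

L 0.50 mM; G 0.050 µM; X 0.23 µM; time 2.0 min

- the state of affairs at 2.0 min: stopped, and by what, or still going (it is still moving / forward and back rates have come level / all of L has reacted / no working catalyst is left)
- the Q standing at 2.0 min, as a percentage of the L charged

- percentages count the L that a species holds: one L2 counts as two
- where a step has two of a species, its rate is k times that concentration squared, and two are used at each turn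
- the reaction counts as stopped when no species that holds the L changes by six tenths of a point or more over the second half of the time
- run time (flask): 2.0 min

L leaves by two routes, so I look for what stays nearly constant while they compete. The first such thing is free G. Pairing alone gives L a first half-life of 2.63 s, and X binds G with a relaxation half-life of 0.517 s, which is shorter. With X in excess, I freeze c(G) at 0.0337 µM.

The second is the denominator of the enzyme's rate law, which I call the brake, D. My carried quantity is the crossover concentration, 0.182 mM: the enzyme's rate constant times free G, over twice the pairing constant. It is the level of L at which the routes take L equally when D is one; this is a selectivity factor with the units of a concentration. With c = crossover/D, a fraction c/(c + c(L)) of the L being used becomes Q, and integrating gives the yield (c/charge)·ln(1 + charge/c).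

I reckon this two ways. With the brake frozen at its start, 1.45, the yield is 40.2%. With the brake at its end, 1.26, reckoned from that Q, it is 43.2%. They part, and the start value cheats: the same formula splits the Q into two equal parts at 0.161 mM of L, a level lower than the charge. So I commit to 43.2%. Late on, the enzyme removes L with a pseudo-first-order half-life of 6.32 s, which over 2.0 min leaves a fraction <0.001% of L, so I expect L to be used up.

The forecast says all of L has reacted and 43%, judging that “a bit over two fifths of the L ends up as Q”.

The flask gives all of L has reacted and 44.3%, 1.1 percentage points above my reckoning, with L at 0%. Free G in this flask reads 68.9% of its charge at 2.00 min, against the 67.4% I froze, and G.X holds 31.1%. The neighbouring flask charges 0.20 mM of L and keeps the crossover at 0.182 mM. Its end brake is 1.17, so the rule gives it 64.3%, and that flask gives 66.4%.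

The constants used here are made up; the flask was simulated.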